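Ring A (C1, C2, C3, C4, C5, C10; eudesmane numbering) carries a 1,3-dioxygen pattern (C1–OH, C3–O) and a C3–C4–C5 array next to the ring fusion. This is the retron of an aldol at C1–C2 plus an aldol condensation at C4–C5. Acetone therefore serves as C2–C3–C4 and is stitched onto a ring B 2-formyl-2-methylcyclohexanone, whose quaternary C10 holds aldehyde C1 and ketone C5, in one proline-catalysed [3+3] aldol/aldol-condensation that also sets C1. A Birch reduction then fixes the trans ring fusion and its enolate takes up C15; Luche reduction, caffeoylation and desilylation finish.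

Key step: step 4

Remark: compound 1 is assumed to be a catalogue building block in its (S) form. Decalin compounds are named with eudesmane numbering (ring A = C1, C2, C3, C4, C5, C10; ring B = C5 to C10; C14 = methyl on C10; C15 = carbon on C4; β = the face of the C10 methyl).

Step 1
Reactants: 1 (S)-4-(tert-butyldimethylsilyloxy)cyclohex-2-en-1-one
Product: 2 (3R,4S)-4-(tert-butyldimethylsilyloxy)-3-(propan-2-yl)cyclohexan-1-one
Conditions: i-PrMgCl, CuBr·SMe2 (10 mol %), THF, –78 to –40 °C; aq. NH4Cl
Reagents that add atoms: isopropylmagnesium chloride, CC(C)[Mg]Cl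
Why: Copper-catalysed conjugate addition of a Grignard reagent, in which the isopropyl group should enter anti to the neighbouring silyloxy group (substrate control) and so set C7 in the trans-diequatorial 7β-isopropyl/8α-oxygen arrangement.

Step 2
Reactants: 2 (3R,4S)-4-(tert-butyldimethylsilyloxy)-3-(propan-2-yl)cyclohexan-1-one
Product: 3 (2Z,4S,5R)-4-(tert-butyldimethylsilyloxy)-2-(hydroxymethylidene)-5-(propan-2-yl)cyclohexan-1-one
Conditions: NaH, HCO2Et, EtOH (cat.), THF, 0 °C to rt; 1 M HCl
Reagents that add atoms: ethyl formate, CCOC=O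
Why: Claisen formylation under equilibrating conditions should go to the less hindered α-methylene (the future C10, remote from the isopropyl group) and give the chelated enol; no stereocentre is formed.

Step 3
Reactants: 3 (2Z,4S,5R)-4-(tert-butyldimethylsilyloxy)-2-(hydroxymethylidene)-5-(propan-2-yl)cyclohexan-1-one
Product: 4 (1S,4R,5S)-5-(tert-butyldimethylsilyloxy)-1-methyl-2-oxo-4-(propan-2-yl)cyclohexane-1-carbaldehyde
Conditions: MeI, K2CO3, acetone, rt
Reagents that add atoms: iodomethane, CI
Why: C-alkylation of a β-keto aldehyde enolate, in which iodomethane should approach C10 axially on the half-chair that keeps isopropyl and silyloxy equatorial, so that the methyl ends cis to isopropyl and trans to the silyloxy group (10β-methyl).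

Step 4
Reactants: 4 (1S,4R,5S)-5-(tert-butyldimethylsilyloxy)-1-methyl-2-oxo-4-(propan-2-yl)cyclohexane-1-carbaldehyde; 5 acetone
Product: 8 8α-(tert-butyldimethylsilyloxy)-1β-hydroxy-15-noreudesm-4-en-3-one, via aldol adduct 6 (not isolated), via ring-fusion ketol 7 (not isolated)
Conditions: L-proline (30 mol %), acetone/DMSO (1:4), rt; acetone evaporated; 50 °C
Reagents that add atoms: none
Why: The proline enamine of acetone adds to the aldehyde of 4 through the hydrogen-bonded enamine/carboxylic acid transition state (C1–C2 bond, adduct 6); after the excess acetone is removed, the enamine on the methyl side of the new methyl ketone attacks the ring ketone C5 and the tertiary ketol 7 loses water to the conjugated enone (C4–C5 bond). The closest known reaction types are the proline-catalysed acetone aldol with α-quaternary aldehydes and the Hajos–Parrish-type proline-catalysed aldol cyclodehydration of 1,5-diketones, run here in one pot as a Robinson-type [3+3] annulation. Ring A closes by a 6-(enolendo)-exo-trig aldol addition. The surviving new stereocentre C1 is set by the catalyst, since (S)-proline gives (R)-carbinols with α-branched aldehydes and this corresponds to 1β-OH, whereas the C5 ketol centre is erased on dehydration. The step needs attack at the aldehyde and not the ketone (secured by the much higher electrophilicity of the non-enolisable formyl group) and closure through C4 and not C2 (C2 would give a four-membered ring, and the bridged ketol from the ring-ketone enamine cannot dehydrate and reverts). It also needs dehydration of the tertiary C5 ketol only, which the mild, base-free conditions should favour over loss of the secondary C1 carbinol.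

Step 5
Reactants: 8 8α-(tert-butyldimethylsilyloxy)-1β-hydroxy-15-noreudesm-4-en-3-one
Product: 9 8α-(tert-butyldimethylsilyloxy)-1β-(triethylsilyloxy)-15-noreudesm-4-en-3-one
Conditions: TESOTf, 2,6-lutidine, CH2Cl2, –78 °C
Reagents that add atoms: triethylsilyl trifluoromethanesulfonate, CC[Si](CC)(CC)OS(=O)(=O)C(F)(F)F
Why: Silylation of the secondary carbinol blocks retro-aldol cleavage in the basic steps that follow and leaves C3–OH as the only free hydroxyl at the acylation stage.

Step 6
Reactants: 9 8α-(tert-butyldimethylsilyloxy)-1β-(triethylsilyloxy)-15-noreudesm-4-en-3-one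
Product: 11 15-(dimethylamino)-8α-(tert-butyldimethylsilyloxy)-1β-(triethylsilyloxy)-4βH,5αH-eudesman-3-one, via lithium enolate 10 (not isolated)
Conditions: Li (2.2 equiv), NH3(l)/THF, t-BuOH (1 equiv), –78 °C; NH3 removed; CH2=NMe2+ I–, THF, –78 to 0 °C; aq. NH4Cl
Reagents that add atoms: N,N-dimethylmethyleneiminium iodide (Eschenmoser's salt), C=[N+](C)C.[I-]
Why: Birch-type dissolving-metal reduction of the enone should protonate C5 axially from the α face (trans-decalin, 5α-H) and leave the regiodefined C3–C4 lithium enolate, which is aminomethylated at C4 in a Mannich reaction; the C4 configuration (drawn equatorial) is erased in step 7.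

Step 7
Reactants: 11 15-(dimethylamino)-8α-(tert-butyldimethylsilyloxy)-1β-(triethylsilyloxy)-4βH,5αH-eudesman-3-one
Product: 13 8α-(tert-butyldimethylsilyloxy)-1β-(triethylsilyloxy)-5αH-eudesm-4(15)-en-3-one, via methiodide 12 (not isolated)
Conditions: MeI, MeOH, rt; then aq. NaHCO3/CH2Cl2, rt
Reagents that add atoms: none
Why: N-Quaternisation followed by Hofmann-type β-elimination (E1cB) of trimethylamine should give the exocyclic enone, and the weak base is chosen to avoid isomerisation to the endocyclic enone and loss of the C1 silyloxy group.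

Step 8
Reactants: 13 8α-(tert-butyldimethylsilyloxy)-1β-(triethylsilyloxy)-5αH-eudesm-4(15)-en-3-one
Product: 14 8α-(tert-butyldimethylsilyloxy)-1β-(triethylsilyloxy)-5αH-eudesm-4(15)-en-3β-ol
Conditions: NaBH4, CeCl3·7H2O, MeOH, –78 °C
Reagents that add atoms: none
Why: Luche 1,2-reduction, in which axial hydride delivery from the unhindered α face of the trans-decalin should give the equatorial 3β-alcohol.

Step 9
Reactants: 15 (E)-caffeic acid
Product: 17 (E)-3,4-bis(tert-butyldimethylsilyloxy)cinnamic acid, via tris-silylated caffeate 16 (not isolated)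
Conditions: TBSCl (3.5 equiv), imidazole, DMF, rt; then AcOH/THF/H2O, rt
Reagents that add atoms: tert-butyldimethylsilyl chloride, CC(C)(C)[Si](C)(C)Cl
Why: Exhaustive silylation followed by selective hydrolysis of the far more labile silyl ester should free the acid while the two aryl silyl ethers stay.

Step 10
Reactants: 14 8α-(tert-butyldimethylsilyloxy)-1β-(triethylsilyloxy)-5αH-eudesm-4(15)-en-3β-ol; 17 (E)-3,4-bis(tert-butyldimethylsilyloxy)cinnamic acid
Product: 18 8α-(tert-butyldimethylsilyloxy)-1β-(triethylsilyloxy)-5αH-eudesm-4(15)-en-3β-yl (E)-3,4-bis(tert-butyldimethylsilyloxy)cinnamate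
Conditions: EDC·HCl, DMAP, CH2Cl2, 0 °C to rt
Reagents that add atoms: none
Why: Steglich esterification of the only free hydroxyl, which does not touch the C3–O bond or the E-alkene, so both configurations are retained.

Step 11
Reactants: 18 8α-(tert-butyldimethylsilyloxy)-1β-(triethylsilyloxy)-5αH-eudesm-4(15)-en-3β-yl (E)-3,4-bis(tert-butyldimethylsilyloxy)cinnamate
Product: 19 (1R,3S,5S,7R,8S,10R)-1,8-dihydroxyeudesm-4(15)-en-3-yl (E)-3-(3,4-dihydroxyphenyl)prop-2-enoate (1β,8α-dihydroxy-5αH-eudesm-4(15)-en-3β-yl caffeate)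
Conditions: HF·pyridine, pyridine, THF, 0 °C to rt
Reagents that add atoms: none
Why: Buffered fluoride desilylation should cleave the two aryl silyl ethers, the C8 tert-butyldimethylsilyl ether and the C1 triethylsilyl ether while the allylic cinnamate ester and the catechol survive.

Compound list
1 | (S)-4-(tert-butyldimethylsilyloxy)cyclohex-2-en-1-one | O=C1C=C[C@@H](O[Si](C)(C)C(C)(C)C)CC1 | starting material
2 | (3R,4S)-4-(tert-butyldimethylsilyloxy)-3-(propan-2-yl)cyclohexan-1-one | O=C1CC[C@H](O[Si](C)(C)C(C)(C)C)[C@@H](C(C)C)C1 | intermediate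
3 | (2Z,4S,5R)-4-(tert-butyldimethylsilyloxy)-2-(hydroxymethylidene)-5-(propan-2-yl)cyclohexan-1-one | O/C=C1/C[C@H](O[Si](C)(C)C(C)(C)C)[C@@H](C(C)C)CC1=O | intermediate
4 | (1S,4R,5S)-5-(tert-butyldimethylsilyloxy)-1-methyl-2-oxo-4-(propan-2-yl)cyclohexane-1-carbaldehyde | O=C[C@]1(C)C[C@H](O[Si](C)(C)C(C)(C)C)[C@@H](C(C)C)CC1=O | intermediate
5 | acetone | CC(C)=O | starting material
6 | (2S,4S,5R)-4-(tert-butyldimethylsilyloxy)-2-[(1R)-1-hydroxy-3-oxobutyl]-2-methyl-5-(propan-2-yl)cyclohexan-1-one (aldol adduct) | CC(=O)C[C@@H](O)[C@]1(C)C[C@H](O[Si](C)(C)C(C)(C)C)[C@@H](C(C)C)CC1=O | intermediate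
7 | 8α-(tert-butyldimethylsilyloxy)-1β,5β-dihydroxy-15-noreudesman-3-one (cis-fused ketol; C5 drawn as the cis ketol, erased on dehydration) | O=C1C[C@@H](O)[C@]2(C)C[C@H](O[Si](C)(C)C(C)(C)C)[C@@H](C(C)C)C[C@]2(O)C1 | intermediate
8 | 8α-(tert-butyldimethylsilyloxy)-1β-hydroxy-15-noreudesm-4-en-3-one | O=C1C[C@@H](O)[C@]2(C)C[C@H](O[Si](C)(C)C(C)(C)C)[C@@H](C(C)C)CC2=C1 | intermediate
9 | 8α-(tert-butyldimethylsilyloxy)-1β-(triethylsilyloxy)-15-noreudesm-4-en-3-one | O=C1C[C@@H](O[Si](CC)(CC)CC)[C@]2(C)C[C@H](O[Si](C)(C)C(C)(C)C)[C@@H](C(C)C)CC2=C1 | intermediate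
10 | lithium 8α-(tert-butyldimethylsilyloxy)-1β-(triethylsilyloxy)-15-nor-5αH-eudesm-3-en-3-olate (lithium enolate) | C1=C(O[Li])C[C@@H](O[Si](CC)(CC)CC)[C@]2(C)C[C@H](O[Si](C)(C)C(C)(C)C)[C@@H](C(C)C)C[C@@H]12 | intermediate
11 | 15-(dimethylamino)-8α-(tert-butyldimethylsilyloxy)-1β-(triethylsilyloxy)-4βH,5αH-eudesman-3-one (Mannich base) | CN(C)C[C@@H]1C(=O)C[C@@H](O[Si](CC)(CC)CC)[C@]2(C)C[C@H](O[Si](C)(C)C(C)(C)C)[C@@H](C(C)C)C[C@@H]12 | intermediate
12 | methiodide of 11 (trimethylammonium iodide at C15) | C[N+](C)(C)C[C@@H]1C(=O)C[C@@H](O[Si](CC)(CC)CC)[C@]2(C)C[C@H](O[Si](C)(C)C(C)(C)C)[C@@H](C(C)C)C[C@@H]12.[I-] | intermediate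
13 | 8α-(tert-butyldimethylsilyloxy)-1β-(triethylsilyloxy)-5αH-eudesm-4(15)-en-3-one | C=C1C(=O)C[C@@H](O[Si](CC)(CC)CC)[C@]2(C)C[C@H](O[Si](C)(C)C(C)(C)C)[C@@H](C(C)C)C[C@@H]12 | intermediate
14 | 8α-(tert-butyldimethylsilyloxy)-1β-(triethylsilyloxy)-5αH-eudesm-4(15)-en-3β-ol | C=C1[C@@H](O)C[C@@H](O[Si](CC)(CC)CC)[C@]2(C)C[C@H](O[Si](C)(C)C(C)(C)C)[C@@H](C(C)C)C[C@@H]12 | intermediate
15 | (E)-caffeic acid | OC(=O)/C=C/c1ccc(O)c(O)c1 | starting material
16 | tert-butyldimethylsilyl (E)-3,4-bis(tert-butyldimethylsilyloxy)cinnamate | CC(C)(C)[Si](C)(C)OC(=O)/C=C/c1ccc(O[Si](C)(C)C(C)(C)C)c(O[Si](C)(C)C(C)(C)C)c1 | intermediate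
17 | (E)-3,4-bis(tert-butyldimethylsilyloxy)cinnamic acid | OC(=O)/C=C/c1ccc(O[Si](C)(C)C(C)(C)C)c(O[Si](C)(C)C(C)(C)C)c1 | intermediate
18 | 8α-(tert-butyldimethylsilyloxy)-1β-(triethylsilyloxy)-5αH-eudesm-4(15)-en-3β-yl (E)-3,4-bis(tert-butyldimethylsilyloxy)cinnamate | C=C1[C@@H](OC(=O)/C=C/c2ccc(O[Si](C)(C)C(C)(C)C)c(O[Si](C)(C)C(C)(C)C)c2)C[C@@H](O[Si](CC)(CC)CC)[C@]2(C)C[C@H](O[Si](C)(C)C(C)(C)C)[C@@H](C(C)C)C[C@@H]12 | intermediate
19 | (1R,3S,5S,7R,8S,10R)-1,8-dihydroxyeudesm-4(15)-en-3-yl (E)-caffeate | C=C1[C@@H](OC(=O)/C=C/c2ccc(O)c(O)c2)C[C@@H](O)[C@]2(C)C[C@H](O)[C@@H](C(C)C)C[C@@H]12 | target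

Total step count: 11. Longest linear sequence: 10 steps (steps 1 to 8, 10 and 11); step 9 is a one-step side branch.

Steps most likely to fail

Step 4. The cascade may stall at the open-chain aldol because the proline enamine attacks the hindered ring ketone too slowly. Forcing it may cause β-elimination or retro-aldol loss of the C1 carbinol, and a mismatch between catalyst and the C10 centre may erode facial selectivity. The fallback sets out from 4 and makes the sequence stepwise. The proline aldol is stopped at room temperature and the aldol adduct 6 is isolated. Its carbinol is capped with TESOTf/2,6-lutidine to give the triethylsilyl ether of the aldol adduct F1, which can no longer undergo retro-aldol cleavage. Ring A is then closed by a classical enolate-mediated Robinson-type cyclodehydration (KOt-Bu cat., t-BuOH/THF, 0 °C to rt). This delivers 9 directly, so the route is rejoined at 9 and step 5 is not needed.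

Step 6. The enolate may be protonated before it meets the iminium salt, residual amide or alkoxide may consume the iminium salt, the ketone may be over-reduced, or the C1 silyloxy group may be lost by E1cB in the basic medium. The fallback sets out from 9. After the same Li/NH3 reduction the enolate is trapped with TMSCl/Et3N and the trimethylsilyl enol ether F2 is isolated. A Mukaiyama–Mannich reaction of this neutral enol ether with Eschenmoser's salt in CH2Cl2, free of strong base, should then give 11, where the route is rejoined.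

Step 3. The ambident enolate may be methylated on oxygen, the α-formyl ketone may be deformylated by retro-Claisen cleavage under base, and iodomethane may approach equatorially and give the C10 epimer. The fallback sets out from 2 and carries C1 as an ester. Thermodynamic methoxycarbonylation (NaH, dimethyl carbonate, THF, reflux) gives the enolised β-keto ester F3. C-methylation (K2CO3, MeI, acetone) gives the quaternary methyl ester F4, which is stable to chromatography so that any C10 epimer can be removed there. LiAlH4 reduces ester and ketone to the diol F5 (C5 epimers), and Swern oxidation of both carbinols returns to the route at 4.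

Further compounds
F1 | step 4 | (2S,4S,5R)-4-(tert-butyldimethylsilyloxy)-2-methyl-2-[(1R)-3-oxo-1-(triethylsilyloxy)butyl]-5-(propan-2-yl)cyclohexan-1-one | CC(=O)C[C@@H](O[Si](CC)(CC)CC)[C@]1(C)C[C@H](O[Si](C)(C)C(C)(C)C)[C@@H](C(C)C)CC1=O
F2 | step 6 | 8α-(tert-butyldimethylsilyloxy)-1β-(triethylsilyloxy)-3-(trimethylsilyloxy)-15-nor-5αH-eudesm-3-ene | C1=C(O[Si](C)(C)C)C[C@@H](O[Si](CC)(CC)CC)[C@]2(C)C[C@H](O[Si](C)(C)C(C)(C)C)[C@@H](C(C)C)C[C@@H]12
F3 | step 3 | methyl (4R,5S)-5-(tert-butyldimethylsilyloxy)-2-hydroxy-4-(propan-2-yl)cyclohex-1-ene-1-carboxylate | OC1=C(C(=O)OC)C[C@H](O[Si](C)(C)C(C)(C)C)[C@@H](C(C)C)C1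
F4 | step 3 | methyl (1R,4R,5S)-5-(tert-butyldimethylsilyloxy)-1-methyl-2-oxo-4-(propan-2-yl)cyclohexane-1-carboxylate | COC(=O)[C@]1(C)C[C@H](O[Si](C)(C)C(C)(C)C)[C@@H](C(C)C)CC1=O
F5 | step 3 | (2S,4S,5R)-4-(tert-butyldimethylsilyloxy)-2-(hydroxymethyl)-2-methyl-5-(propan-2-yl)cyclohexan-1-ol (C1 epimers) | OC[C@]1(C)C[C@H](O[Si](C)(C)C(C)(C)C)[C@@H](C(C)C)CC1O
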